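(The data are calculated for an exercise; the scatter is artificial.)

One ratio carries this flask: total product at the plateau, over [substrate] times [coupling partner] taken at their mean values, with both substrates counted as one pool.

common to all: racemization catalyst 110 mM

| charge | left-handed substrate | right-handed substrate | coupling partner | free catalyst | remark | time |
|---|---|---|---|---|---|---|
| winter | 0.67 M | 0.67 M | 2.2 M | 5 mM | run made earlier |  |
| spring | 1 M | 1 M | 1.1 M | 5 mM | run made earlier |  |
| flask | 1.0 M | 1.0 M | 2.20 M | 5.0 mM |  | 20 h |

| run | time / h | left-handed product / % | right-handed product / % | left-handed substrate / % |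
|---|---|---|---|---|
| winter | 3.00 | 17.7 | 3.4 | 37.9 |
| winter | 6.00 | 19.5 | 4.9 | 39.1 |
| winter | 10.0 | 18.8 | 2.3 | 38.6 |
| winter | 12.0 | 18.5 | 3.6 | 39.9 |
| winter | 15.0 | 19.1 | 5.7 | 38.2 |
| spring | 3.00 | 8.8 | 3.0 | 44.1 |
| spring | 6.00 | 9.8 | 1.7 | 42.9 |
| spring | 10.0 | 10.1 | 0.8 | 45.3 |
| spring | 12.0 | 9.1 | 1.2 | 43.9 |
| spring | 15.0 | 9.0 | 1.9 | 44.0 |

(standard deviation of a reading: 1 percentage point)

- excess of left-handed product over right-handed product in the product at 2.0 h
- excess of left-handed product over right-handed product in the product at 20 h
- part of the left-handed substrate and right-handed substrate charged together that has reacted at 20 h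

- free catalyst is single-handed; left-handed substrate and right-handed substrate are mirror images of each other, charged as a racemate, each of them at the stated concentration
- on the list of suspects stand: coupling partner + free catalyst + left-handed substrate -> free catalyst + left-handed product; left-handed substrate + racemization catalyst <-> right-handed substrate + racemization catalyst; free catalyst -> spent catalyst B; 2 racemization catalyst -> spent catalyst A; coupling partner + free catalyst + right-handed substrate -> free catalyst + right-handed product
- an excess is the difference of the two amounts in percent of their sum
- an excess is below zero if the other one leads

We read the columns first. Left-handed product goes from 17.7% at 3.00 h to 19.1% at 15.0 h in the winter run and from 8.8% to 9.0% in the spring run, steps near the scatter of 1 percentage point, so we read coupling as stopped by the first row. The column means are 18.7% left and 3.98% right in winter, and 9.36% and 1.72% in spring. The winter left-handed substrate averages 38.7%, against 38.6% for an equal split of the unreacted part, so over these rows one pool will do.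

On the charges, the plateaus read 0.304 M in the winter run and 0.222 M in the spring run. Taking each mean as the charge less half the plateau, the ratio is 0.125 /M in winter and 0.119 /M in spring, although spring had half the winter partner. Pooled, 0.122 /M is the reach of a 5.0 mM catalyst charge: plateau product per unit of mean [substrate] times mean [coupling partner]. Integrating the winter curve exactly gives 0.126 /M, which is higher by 1.05%, the price of using the mean.

For the flask, the ratio becomes a quadratic in the plateau, and we get 0.431 M, or 21.6% reacted. The pooled means give an excess of 66.3%, which we take for both asked times.

The forecast says 66%, 66% and 21.5%, holding that “the coupling catalyst dies early”. The flask gives 61.1%, 61.2% and 22.0%.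

    coupling partner + free catalyst + left-handed substrate → free catalyst + left-handed product (k = 34.0 /M²/h)
    left-handed substrate + racemization catalyst ⇌ right-handed substrate + racemization catalyst, rate k2*[racemization catalyst]*[left-handed substrate] forward; the back reaction follows from the equilibrium constant (k = 5.50 /M/h)
    free catalyst → spent catalyst B (k = 0.800 /h)
    2 racemization catalyst → spent catalyst A (k = 0.920 /M/h)
    coupling partner + free catalyst + right-handed substrate → free catalyst + right-handed product (k = 7.60 /M²/h)

In the flask, free catalyst stands at 20.2% at 2.00 h and 0.0335% at 10.0 h, when racemization catalyst still stands at 33.1% and each substrate at 38.9%. The flask's reacted part gives a reach of 0.125 /M, against our 0.122 /M. With this reach, the neighbouring flask at 1.3 M of coupling partner reckons to 13.6% reacted. That neighbouring flask gives 13.7% reacted, at an excess of 62.1%.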